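**Strategy.** The cis-fused γ-lactone on the cyclohexane ring (tetrahydroindole numbering: C4–C, C5–O) is read as a cyclobutanone that has taken up one oxygen atom, and the cyclohexane ring on the pyrrole as a vinylpyrrole Diels–Alder retron. The key step is a catalyst-controlled, endo-selective [4+2] cycloaddition of cyclobutenone to a monocyclic push–pull 5-[(E)-butenyl]pyrrole-2-carboxylate: it forms C3a–C4 and C5–C6, closes the carbocycle and sets C4, C5 and C6 in one event. Baeyer–Villiger oxygen insertion then gives the lactone; the azepane is closed afterwards at C7 anti to the ethyl group, and the side-chain lactone is attached last.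

Key step: step 5

Remark on locants: the pyrrole–cyclohexane unit is numbered throughout as a 4,5,6,7-tetrahydroindole (N1, C2, C3, C3a, C4, C5, C6, C7, C7a). In the target C2 carries the side-chain lactone (carbinol carbon C5′, methyl-bearing carbon C3′), C4/C5 carry the fused lactone (α-carbon = C-α), C6 the ethyl group, and N1/C7 are bridged by the azepane. Target descriptors: 4S, 5R, 6R, 7R, C-α S, 5′R, 3′S.

Assumption: boronate 5 and 3-bromocyclobutanone 7 are taken as purchasable; each is otherwise one known step away (hydroboration of but-1-yne with pinacolborane; bromodecarboxylation of 3-oxocyclobutanecarboxylic acid).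

Step 1
Reactants: 1 5-bromo-1H-pyrrole-2-carboxylic acid
Product: 2 benzyl 5-bromo-1H-pyrrole-2-carboxylate
Conditions: BnBr, NaHCO3, DMF, rt
Reagents that add atoms: benzyl bromide, BrCc1ccccc1
Why: Carboxylate O-alkylation (SN2 esterification); hydrogencarbonate does not ionise the pyrrole N–H, so only the ester forms, and this ester later serves as blocking group, polarising group and carbon source (C5′) for the side chain.

Step 2
Reactants: 2 benzyl 5-bromo-1H-pyrrole-2-carboxylate; 3 1-bromo-4-chlorobutane
Product: 4 benzyl 5-bromo-1-(4-chlorobutyl)-1H-pyrrole-2-carboxylate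
Conditions: K2CO3, DMF, 50 °C
Reagents that add atoms: none
Why: N-Alkylation of the pyrrolide (SN2), the N–H being acidified by ester and bromine; the primary bromide reacts much faster than the chloride, which is kept for step 7.

Step 3
Reactants: 4 benzyl 5-bromo-1-(4-chlorobutyl)-1H-pyrrole-2-carboxylate; 5 (E)-but-1-en-1-ylboronic acid pinacol ester
Product: 6 benzyl 5-[(E)-but-1-en-1-yl]-1-(4-chlorobutyl)-1H-pyrrole-2-carboxylate
Conditions: Pd(dppf)Cl2 (5 mol %), K2CO3, 1,4-dioxane/H2O, 80 °C
Reagents that add atoms: none
Why: Suzuki–Miyaura cross-coupling with retention of alkene geometry, so the E (ethyl-outside) diene needed in step 5 should form as one isomer; the unactivated alkyl chloride does not undergo oxidative addition.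

Step 4
Reactants: 7 3-bromocyclobutan-1-one
Product: 8 cyclobut-2-en-1-one
Conditions: n-Bu3N, neat, rt, reduced pressure; distilled into a −78 °C trap, used as CH2Cl2 solution
Reagents that add atoms: none
Why: E1cB-type dehydrobromination of the β-bromo ketone by the tertiary amine; the volatile strained enone is removed from the ammonium salt as it forms.

Step 5
Reactants: 6 benzyl 5-[(E)-but-1-en-1-yl]-1-(4-chlorobutyl)-1H-pyrrole-2-carboxylate; 8 cyclobut-2-en-1-one
Product: 10 tricyclic cyclobutanone (4R,5R,6R), via primary cycloadduct 9 (not isolated)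
Conditions: (R)-o-tolyl-CBS-oxazaborolidine·HNTf2 (20 mol %), 8 (2 equiv), CH2Cl2, −78 → −20 °C; then Et3N, DBU (10 mol %), rt
Reagents that add atoms: none
Why: The cationic oxazaborolidinium binds the cyclobutenone carbonyl; the nucleophilic terminus of the s-cis diene, C3a (the pyrrole β-carbon meta to the ester), attacks the enone β-carbon and the boron enolate closes onto the butenyl terminus C6 in a concerted but asynchronous [4+2] (suprafacial on both partners), after which DBU moves the vinylogously acidic H-3a of adduct 9 to C7 and restores the pyrrole. Closest known reaction types are the Diels–Alder reactions of 2-vinylpyrroles and 2-vinylindoles, the endo-selective cycloadditions of cyclobutenone, and chiral oxazaborolidinium-catalysed Diels–Alder reactions of cyclic enones. The six-membered carbocycle is closed in the [4+2] mode (σ-bonds C3a–C4 and C5–C6), the four-membered ring being carried in intact. C4 and C5 are cis because the dienophile is a cis-cycloalkene, C6 follows from the E alkene (ethyl outside) combined with the endo orientation of the four-membered ring, which puts ethyl, C5–C(=O) and C4–CH2 on one face, and the absolute sense comes from the catalyst shielding one face of the bound enone (should the (R)-catalyst give the mirror image, the (S)-catalyst is used). The step needs regioselectivity (C=O on C5), which the push–pull polarisation secures because the C2 ester makes C6 the electrophilic and C3a the nucleophilic terminus; endo selectivity, which is intrinsic to cyclobutenone; and chemoselectivity over Friedel–Crafts addition, secured because both pyrrole α-positions are substituted, while the N-alkyl group biases the diene towards the s-cis conformer.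

Step 6
Reactants: 10 tricyclic cyclobutanone
Product: 11 tricyclic γ-lactone (4S,5R,6R)
Conditions: 30% aq H2O2, (CF3)2CHOH, 0 °C → rt
Reagents that add atoms: hydrogen peroxide, OO
Why: Baeyer–Villiger oxidation (insertion of one oxygen atom): the strained cyclobutanone is attacked by H2O2 activated by the fluorinated alcohol and the more substituted α-carbon C5 migrates with retention, so oxygen ends on C5 and the cis fusion is kept; the ester-deactivated pyrrole should survive this non-peracid oxidant.

Step 7
Reactants: 11 tricyclic γ-lactone
Product: 12 tetracyclic azepane lactone (4S,5R,6R,7R)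
Conditions: LDA (2.1 equiv), THF/DMPU, −78 → 0 °C, 0.01 M; AcOH, −78 °C
Reagents that add atoms: none
Why: Lateral (vinylogous) enolate alkylation: the first equivalent of base gives the lactone enolate (which also masks the lactone carbonyl), the second removes H-7, which is conjugated through the pyrrole to the C2 ester, and the extended enolate closes the seven-membered ring by intramolecular SN2 on the primary chloride (7-(enolendo)-exo-tet); C7 is set by substrate control, the chain bonding on the face anti to the pseudo-axial C5–O bond and the C6 ethyl group, which is also the more stable trans C6/C7 arrangement.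

Step 8
Reactants: 12 tetracyclic azepane lactone
Product: 15 α-methylene lactone (4R,5R,6R,7R), via Mannich base 13 (not isolated), via ammonium iodide 14 (not isolated)
Conditions: LDA (1.05 equiv), THF, −78 °C; Me2N=CH2+ I−, −78 °C → rt; MeI, MeOH, rt; aq NaHCO3/CH2Cl2, rt
Reagents that add atoms: Eschenmoser's salt (N,N-dimethylmethyleneiminium iodide), C=[N+](C)C.[I-]
Why: α-Methylenation through the lithium enolate (Mannich reaction, N-methylation, E1cB elimination); one equivalent of base reaches only the lactone α-CH2 because H-7 is far less acidic, and the transient α-stereocentre of 13/14 is destroyed in the elimination (the C4 descriptor changes only through CIP priorities).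

Step 9
Reactants: 15 α-methylene lactone
Product: 16 tetracyclic carboxylic acid (4S,5R,6R,7R,αS)
Conditions: H2 (1 atm), 10% Pd/C, EtOAc, rt
Reagents that add atoms: none
Why: Heterogeneous hydrogenation should deliver hydrogen to the exocyclic alkene from the convex face of the cis-fused lactone (the face of H-4 and H-5), placing the new methyl group on the concave face (C-α S), while the benzyl ester is cleaved by hydrogenolysis in the same operation and the pyrrole is left intact.

Step 10
Reactants: 16 tetracyclic carboxylic acid; 17 methyl (R)-3-bromo-2-methylpropanoate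
Product: 20 keto ester (3′S), via organozinc bromide 18 (not isolated), via acid chloride 19 (not isolated)
Conditions: 17, Zn dust, I2 (5 mol %), DMA, 70 °C; separately 16, Me2C=C(Cl)NMe2, CH2Cl2, 0 °C → rt; combine, Pd(PPh3)4 (5 mol %), THF, rt
Reagents that add atoms: none
Why: Zinc insertion into the primary bromide leaves the α-stereocentre untouched, and Negishi acylation of the acid chloride (made under neutral conditions) gives the ketone, since alkylzinc reagents add neither to the lactone nor to the product ketone; the (R)-bromide becomes the (S)-centre C3′ only through the change in CIP priorities.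

Step 11
Reactants: 20 keto ester
Product: 22 target CNP0232452.1, via hydroxy ester 21 (not isolated)
Conditions: (S)-Me-CBS (0.5 equiv), catecholborane (1.5 equiv), toluene, −40 °C; aq NaHCO3 work-up; then 2-hydroxypyridine (20 mol %), toluene, 60 °C
Reagents that add atoms: none
Why: Corey–Bakshi–Shibata reduction, in which the (S)-oxazaborolidine distinguishes the large heteroaryl group from the small CH2R group and is expected to give the (R)-carbinol C5′ (the sense known for aryl alkyl ketones), followed by lactonisation of the γ-hydroxy ester under neutral bifunctional catalysis, which avoids acid ionisation of the pyrrolylcarbinol and base epimerisation of either α-methyl lactone.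

**Compound list**

1 | 5-bromo-1H-pyrrole-2-carboxylic acid | OC(=O)c1ccc(Br)[nH]1 | starting material
2 | benzyl 5-bromo-1H-pyrrole-2-carboxylate | O=C(OCc1ccccc1)c1ccc(Br)[nH]1 | intermediate
3 | 1-bromo-4-chlorobutane | ClCCCCBr | starting material
4 | benzyl 5-bromo-1-(4-chlorobutyl)-1H-pyrrole-2-carboxylate | O=C(OCc1ccccc1)c1ccc(Br)n1CCCCCl | intermediate
5 | (E)-but-1-en-1-ylboronic acid pinacol ester | CC/C=C/B1OC(C)(C)C(C)(C)O1 | starting material
6 | benzyl 5-[(E)-but-1-en-1-yl]-1-(4-chlorobutyl)-1H-pyrrole-2-carboxylate | CC/C=C/c1ccc(C(=O)OCc2ccccc2)n1CCCCCl | intermediate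
7 | 3-bromocyclobutan-1-one | O=C1CC(Br)C1 | starting material
8 | cyclobut-2-en-1-one | O=C1C=CC1 | intermediate
9 | primary cycloadduct: non-aromatic 3a-H tautomer of 10 with C7a=C7 double bond, H-3a trans to the four-membered ring | CC[C@H]1[C@H]2C(=O)C[C@H]2[C@H]2C=C(C(=O)OCc3ccccc3)N(CCCCCl)C2=C1 | intermediate
10 | benzyl (4R,5R,6R)-1-(4-chlorobutyl)-6-ethyl-4,5,6,7-tetrahydroindole-2-carboxylate with a cyclobutanone cis-fused across C4–C5 (C=O carbon on C5, CH2 on C4, ethyl cis to the four-membered ring) | CC[C@H]1[C@H]2C(=O)C[C@H]2c2cc(C(=O)OCc3ccccc3)n(CCCCCl)c2C1 | intermediate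
11 | benzyl (4S,5R,6R)-1-(4-chlorobutyl)-6-ethyl-4,5,6,7-tetrahydroindole-2-carboxylate with a γ-lactone cis-fused across C4–C5 (C4–CH2–C(=O)–O–C5, ethyl cis to O) | CC[C@H]1[C@H]2OC(=O)C[C@H]2c2cc(C(=O)OCc3ccccc3)n(CCCCCl)c2C1 | intermediate
12 | tetracyclic benzyl ester (4S,5R,6R,7R): as 11, with N1 and C7 bridged by (CH2)4 (azepane trans to ethyl) | CC[C@H]1[C@H]2OC(=O)C[C@H]2c2cc(C(=O)OCc4ccccc4)n3c2[C@@H]1CCCC3 | intermediate
13 | Mannich base: 12 with CH2NMe2 on C-α (convex face) | CC[C@H]1[C@H]2OC(=O)[C@H](CN(C)C)[C@H]2c2cc(C(=O)OCc4ccccc4)n3c2[C@@H]1CCCC3 | intermediate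
14 | trimethylammonium iodide of 13 | CC[C@H]1[C@H]2OC(=O)[C@H](C[N+](C)(C)C)[C@H]2c2cc(C(=O)OCc4ccccc4)n3c2[C@@H]1CCCC3.[I-] | intermediate
15 | tetracyclic α-methylene lactone benzyl ester (4R,5R,6R,7R) | CC[C@H]1[C@H]2OC(=O)C(=C)[C@H]2c2cc(C(=O)OCc4ccccc4)n3c2[C@@H]1CCCC3 | intermediate
16 | tetracyclic α-methyl lactone 2-carboxylic acid (4S,5R,6R,7R, C-α S; methyl on the concave face) | CC[C@H]1[C@H]2OC(=O)[C@@H](C)[C@H]2c2cc(C(O)=O)n3c2[C@@H]1CCCC3 | intermediate
17 | methyl (R)-3-bromo-2-methylpropanoate | BrC[C@H](C)C(=O)OC | starting material
18 | [(2R)-3-methoxy-2-methyl-3-oxopropyl]zinc bromide | Br[Zn]C[C@H](C)C(=O)OC | intermediate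
19 | acid chloride of 16 | CC[C@H]1[C@H]2OC(=O)[C@@H](C)[C@H]2c2cc(C(Cl)=O)n3c2[C@@H]1CCCC3 | intermediate
20 | keto ester: 2-[(3S)-4-methoxy-3-methyl-4-oxobutanoyl] derivative of the tetracyclic lactone | CC[C@H]1[C@H]2OC(=O)[C@@H](C)[C@H]2c2cc(C(=O)C[C@H](C)C(=O)OC)n3c2[C@@H]1CCCC3 | intermediate
21 | hydroxy ester: (5′R)-carbinol of 20 | CC[C@H]1[C@H]2OC(=O)[C@@H](C)[C@H]2c2cc([C@H](O)C[C@H](C)C(=O)OC)n3c2[C@@H]1CCCC3 | intermediate
22 | target CNP0232452.1 (4S,5R,6R,7R, C-α S, 5′R, 3′S) | CC[C@H]1[C@H]2OC(=O)[C@@H](C)[C@H]2c2cc([C@H]3C[C@H](C)C(=O)O3)n3c2[C@@H]1CCCC3 | target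

**Step count.** Total: 11 steps. Longest linear sequence: 10 steps (1 → 22 through steps 1–3 and 5–11); step 4 is a one-step side branch.

**Steps most likely to fail**

Step 5. The basic ester carbonyl of the diene may sequester the Lewis acid, or the acid may polymerise cyclobutenone, so that conversion or enantiofacial discrimination falls short; conjugate addition at C3a without ring closure is a further leak. Fallback (catalyst control replaced by racemic cycloaddition plus resolution): 6 and 8 are combined with ZnCl2 in CH2Cl2 at room temperature and the adduct is isomerised with DBU as before, which should give 10 together with the enantiomer of 10 F1; preparative chromatography on a chiral stationary phase separates the two and the route is rejoined at 10.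

Step 7. The C7 carbanion may not form cleanly (attack of the amide base on the benzyl ester, loss of HCl from the side chain, intermolecular alkylation), or the ring closure may show poor facial selectivity. Fallback (cation chemistry and metathesis instead of carbanion alkylation), setting out from 2: N-allylation with allyl bromide (K2CO3, DMF) gives benzyl 1-allyl-5-bromo-1H-pyrrole-2-carboxylate F2; Suzuki coupling with 5 under the conditions of step 3 gives the N-allyl diene F3; cycloaddition with 8 as in step 5 gives the N-allyl cyclobutanone F4, and oxidation as in step 6 the N-allyl lactone F5. Pb(OAc)4 in AcOH, the classical side-chain oxidation of α-alkylpyrrole-2-carboxylates, acetoxylates the α-methylene group C7 to the 7-acetate F6 (epimer mixture). BF3·OEt2 with allyltrimethylsilane ionises it to the azafulvenium ion, which is allylated anti to the C6 ethyl group (Hosomi–Sakurai) to give the 7-allyl lactone F7. Ring-closing metathesis (Grubbs II, CH2Cl2) of the two allyl groups gives the dihydroazepine F8, and hydrogenation of the ring alkene with RhCl(PPh3)3/H2, which spares the benzyl ester, rejoins the route at 12.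

Step 11. The 2-acylpyrrole carbonyl is a vinylogous amide and may be reduced slowly or with poor facial selectivity, and the pyrrolylcarbinol may ionise to an azafulvenium ion with loss of configuration or over-reduction. Fallback (C5′ created by C–C bond formation instead of C=O reduction), setting out from 19: reduction with Bu3SnH/Pd(PPh3)4 gives the aldehyde F9; 17 is converted with NaI in acetone into methyl (R)-3-iodo-2-methylpropanoate F10, and iodine–zinc exchange (Et2Zn, cat. CuI) gives the dialkylzinc F11. Its addition to F9 under Ti(OiPr)4 and a chiral trans-cyclohexane-1,2-bis(trifluoromethanesulfonamide) ligand (the (1S,2S) antipode is expected by analogy with benzaldehyde additions to give the (R)-carbinol) is a catalyst-controlled alkylzinc addition to an aromatic aldehyde and gives 21, where the route is rejoined for the lactonisation of step 11.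

**Further compounds**

F1 | step 5 | enantiomer of 10 | CC[C@@H]1[C@@H]2C(=O)C[C@@H]2c2cc(C(=O)OCc3ccccc3)n(CCCCCl)c2C1
F2 | step 7 | benzyl 1-allyl-5-bromo-1H-pyrrole-2-carboxylate | C=CCn1c(Br)ccc1C(=O)OCc1ccccc1
F3 | step 7 | benzyl 1-allyl-5-[(E)-but-1-en-1-yl]-1H-pyrrole-2-carboxylate | CC/C=C/c1ccc(C(=O)OCc2ccccc2)n1CC=C
F4 | step 7 | N-allyl analogue of cyclobutanone 10 | CC[C@H]1[C@H]2C(=O)C[C@H]2c2cc(C(=O)OCc3ccccc3)n(CC=C)c2C1
F5 | step 7 | N-allyl analogue of lactone 11 | CC[C@H]1[C@H]2OC(=O)C[C@H]2c2cc(C(=O)OCc3ccccc3)n(CC=C)c2C1
F6 | step 7 | 7-acetoxy derivative of F5 (C7 epimer mixture) | CC[C@H]1[C@H]2OC(=O)C[C@H]2c2cc(C(=O)OCc3ccccc3)n(CC=C)c2C1OC(C)=O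
F7 | step 7 | (7R)-7-allyl derivative of F5 (allyl trans to ethyl) | CC[C@H]1[C@H]2OC(=O)C[C@H]2c2cc(C(=O)OCc3ccccc3)n(CC=C)c2[C@@H]1CC=C
F8 | step 7 | dihydroazepine: 12 with a ring C=C between the two central azepane carbons | CC[C@H]1[C@H]2OC(=O)C[C@H]2c2cc(C(=O)OCc4ccccc4)n3c2[C@@H]1CC=CC3
F9 | step 11 | 2-carbaldehyde corresponding to acid 16 | CC[C@H]1[C@H]2OC(=O)[C@@H](C)[C@H]2c2cc(C=O)n3c2[C@@H]1CCCC3
F10 | step 11 | methyl (R)-3-iodo-2-methylpropanoate | IC[C@H](C)C(=O)OC
F11 | step 11 | bis[(2R)-3-methoxy-2-methyl-3-oxopropyl]zinc | COC(=O)[C@@H](C)C[Zn]C[C@H](C)C(=O)OC
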